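Atom numbering used throughout: ring A is C1 (bearing OAc), C2, C3, C4 (Br), C5 (two methyls), C6. C7 is the linking methylene. Ring B is C8, C9, C10, C11, C16. Ring C is C11, C12 (Br), C13, C14, C15 (Me, OH), C16. C17 is the CH2OH carbon on C11.

## Analysis of the target

The target 35 is a cyclohexane (ring A) joined through the single methylene C7 to a trans-fused hydrindane made of cyclopentane ring B and cyclohexane ring C. It has seven stereocentres: C1 and C4 in ring A, and C8, C11, C12, C15 and C16 in the bicycle. In the bicycle H16 is anti to C17, the C12 bromine is equatorial and syn to C17, the C15 hydroxyl is axial and syn to C17 (1,3-diaxial to it), and C7 sits on C8 on the face of H16, trans to the C15 branch. In ring A the acetoxy group is axial and cis to the equatorial C4 bromine, with C7 equatorial. Both bromines are secondary and flanked by a quaternary carbon, so each must be placed with inversion at a neopentylic centre without elimination or skeletal shift. The tertiary acetate must be formed beside a free tertiary alcohol and a neopentyl primary alcohol. Ring A and the bicycle do not communicate stereochemically across C7, so ring A must arrive enantiopure and C1 must be set by the conformation of ring A alone. The route rests on one feature of ring B: C8 carries a one-carbon branch (C7) directly beside the fusion carbon C16. That is the pattern left when a six-membered ring C16–C8–C7–C9–C10–C11 ejects C7 as a formyl group while C9 moves from C7 to C8.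

## Retrosynthetic reasoning

**C7–C1.** 35 differs from 34 only by two silyl ethers. 34 is cut at C7–C1 into the primary iodide 28 and the ketone 32. C7 is the only link between the two ring systems, the bond ends at a tertiary carbinol, and the cut separates two pieces that each carry their own stereocentres. The forward reaction has to generate a C7 nucleophile from a primary iodide in the presence of secondary bromides, add it to the equatorial side of the ketone, and acetylate the resulting alkoxide before the other tertiary oxygen is unmasked.

**Ring A ketone.** The C4–Br bond of 32 is traced through the ketal 31 to the C–O bond of alcohol 30 with inversion, and 30 to the prochiral ketone 29. A reagent-controlled reduction then fixes the absolute configuration of ring A, which nothing in the bicycle could control.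

**C15.** 28 goes back through 27 to the tertiary alcohol 26, which is cut at C15–CH3 to the ketone 25, and 25 to the methylene compound 23. The face of C15 anti to C17 is the only open one, so a methyl nucleophile gives the axial hydroxyl directly. C15 is carried as a methylene group up to this point because a carbonyl or carbinol there would not survive the ring contraction.

**The bromides of the bicycle.** Both C–Br bonds of 23 are traced to C–O bonds in diol 22. The axial C12 alcohol comes from the ketone of 21 by equatorial hydride delivery, the C7 alcohol from the aldehyde, and 21 from the ketal 20.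

**Ring B (key disconnection).** In 20 the C8–C9 bond is broken and C9 is rejoined to C7, which leads to the trans-decalin hydroxy mesylate 19. This converts a trans-hydrindane with three contiguous stereocentres into a six-six system with a locked chair, whose stereocentres follow from well-understood decalin chemistry. The forward reaction must move the ring bond, not hydride, and must invert C8.

**Mesylate, methylene and diol.** 19 comes from the cis-diol 17 by sulfonylation of the equatorial oxygen. The methylene group of 17 is unveiled from the aminomethyl group of 15 by Cope elimination, and 15 comes from the alkene 14 by osmium-catalysed dihydroxylation. The order matters: the exocyclic alkene is released only after the dihydroxylation, so that 14 offers osmium a single alkene.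

**Ring fusion and alkene position.** 14 is traced to the allylic alcohol 11 by reductive 1,3-transposition, and 11 to the enone 10. Dissolving-metal reduction of the enone is ruled out because C15 must already carry its substituent (it is activated only while the enone is present) and a γ-heteroatom would be at risk. Enolization of a saturated C7 ketone would place the alkene on the C9 side. The transposition sets H16 anti to C17 and puts the alkene at C7=C8 in one step.

**C15 branch and C12 protection.** 10 is cut at C15–CH2N (vinylogous Mannich reaction) to the ketal 8, and 8 to the enedione 7. C15 is the γ-carbon of the enone and can be functionalized only at this stage.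

**Decalin.** 7 is opened by a retro-Robinson annulation through triketone 6 to the dione 4 and enone 5. An amino-acid-derived catalyst sets C11. 4 is cut at C11–C17 to the masked dione 1 and the chloromethyl silyl ether 2, which brings in C17 already protected.

## Alternatives that were turned down

**Alternative 1: bromonium cyclization closes ring A last.** The disconnection removes C5–C6, C4–Br and C1–O together and leads to the open-chain diene A1. In the forward step a vanadium bromoperoxidase with bromide and peroxide would put bromonium on the C4=C5 alkene, the C1=C6 methylene would attack C5, and water would capture the C1 cation to give the bromohydrin A2, which is then acetylated. This is biomimetic and makes ring A, both its stereocentres and the C–Br bond in one step. The anti-addition in a chair places bromine equatorial without any substitution at a neopentylic carbon. On the number of steps for ring A and on the C4 bromide it is stronger than the chosen route. Against it: the alkene is remote from every stereocentre, so the absolute sense at C4 and C1 rests wholly on an enzyme whose tolerance for so large and polar a substrate is unknown, and such enzymes often release free hypobromite. The C1 cation can lose a proton or be captured by the C15 hydroxyl through a six-membered ether instead of water. A1 still contains the whole bromo-hydrindane, so the hard part is not simplified. The chosen route instead fixes ring A by a reagent-controlled reduction and a known inversion, and keeps its main risk at an early, cheap stage.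

**Alternative 2: intramolecular Diels–Alder reaction of a bromoacrylate.** The disconnection cuts C11–C16 and C12–C13 and leads to the nonatriene A3. On heating or with an aluminium Lewis acid it would close rings B and C together to the hydrindene ester A4. This forms two rings, the quaternary C11, C16 and the C12 bromide in one step, and the bromine arrives on an sp2 carbon with its configuration fixed by alkene geometry. On convergence and on the C12 bromide it is stronger than the chosen route. Against it: the dienophile is fully substituted at C11 and carries bromine at C12, which makes it hindered and unreactive. Nonatrienes give trans-hydrindanes with poor endo/exo control, and only the single stereocentre C8 on the tether can steer the facial sense. Afterwards the C14=C15 alkene of A4 must be hydrated with oxygen on the hindered face syn to the ester, and the ester must be reduced next to a β-bromide. The chosen route is longer, but each stereocentre of the bicycle is set on a rigid trans-decalin by a reaction whose facial preference is predictable.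

**Alternative 3: samarium ketyl–enone closure of ring C.** The disconnection cuts C14–C15 and leads to the cyclopentane keto enone A5. Divalent samarium with a proton source would form the C15 ketyl, which adds to the enone terminus C14 in a 6-endo closure to give A6. This builds ring C and the C15 carbinol in one mild step, and chelation of samarium between ketyl and ester could place the hydroxyl syn to C17. On the C15 centre it is about as strong as the Grignard addition of the chosen route. Against it: the vinyl ketone is reduced at least as readily as the methyl ketone and tends to oligomerize. A5 is a non-enolizable β-keto ester open to retro-Claisen cleavage, and its C16 is epimerizable, so the trans fusion is not secured. A6 still needs the same invertive bromination at C12 as the chosen route, plus an ester reduction beside a ketone. A5 itself, a cyclopentane with a quaternary carbon and three contiguous stereocentres, would also have to be made first, so the difficulty is moved and not removed. The chosen route makes that cyclopentane from a decalin in which the same centres are easy to set.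

Key step: step 10

Remark: 1, 2, 5 and 29 are taken to be catalogue compounds.
Remark: compounds 10 to 16 carry a stereocentre at C15 that is erased in step 8. The epimer with the aminomethyl group anti to C17 is drawn, and a mixture of epimers would serve equally.

## Route

Step 1
Reactants: 1 1,5-dimethoxycyclohexa-1,4-diene; 2 (chloromethoxy)tri(propan-2-yl)silane
Product: 4 2-[(triisopropylsilyloxy)methyl]cyclohexane-1,3-dione, via alkylated bis-enol ether 3 (not isolated)
Conditions: t-BuLi, HMPA, THF, −78 °C; then 2; then 1 M HCl, THF, 25 °C
Reagents that add atoms: water O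
Why: Alkylation of a metallated 1,5-dimethoxycyclohexa-1,4-diene: the CH2 between the two enol ether carbons is lithiated and alkylated by the α-chloro ether, so C17 enters on carbon without the O-alkylation that a free dione would suffer. Mild acid then unmasks the 1,3-dione while the primary triisopropylsilyl ether holds.

Step 2
Reactants: 4 2-[(triisopropylsilyloxy)methyl]cyclohexane-1,3-dione; 5 but-3-en-2-one
Product: 7 (S)-8a-[(triisopropylsilyloxy)methyl]-3,4,8,8a-tetrahydronaphthalene-1,6(2H,7H)-dione, via triketone 6 (not isolated)
Conditions: 5, Et3N (cat.), neat, 25 °C; then N-tosyl-(Sa)-binam-L-prolinamide (5 mol %), PhCO2H (cat.), 25 °C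
Reagents that add atoms: none
Why: Robinson annulation (Michael addition, then enamine-mediated aldol condensation of the Hajos–Parrish–Eder–Sauer–Wiechert type). The L-proline-derived catalyst chooses between the two enantiotopic ring carbonyls and should set C11 as S, the sense it gives with an angular methyl group.

Step 3
Reactants: 7 (S)-enedione
Product: 8 C12 ethylene ketal of 7 (dioxolane at the saturated carbonyl with the enone intact)
Conditions: HOCH2CH2OH, p-TsOH (cat.), 4 Å MS, 25 °C
Reagents that add atoms: ethane-1,2-diol OCCO
Why: Acid-catalysed ketalization; the saturated C12 ketone is far more electrophilic than the vinylogous enone carbonyl, as in the parent angular-methyl enedione.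

Step 4
Reactants: 8 C12 ketal enone
Product: 10 C15-(dimethylaminomethyl) enone, via silyl dienol ether 9 (not isolated)
Conditions: TBSOTf, Et3N, CH2Cl2, 0 → 25 °C; then Me2N=CH2+ I−, CH2Cl2, 25 °C; aq. NaHCO3
Reagents that add atoms: N,N-dimethylmethyleneiminium iodide C[N+](C)=C.[I-]; tert-butyldimethylsilyl triflate CC(C)(C)[Si](C)(C)OS(=O)(=O)C(F)(F)F (silicon in 9 only)
Why: Vinylogous Mannich reaction: under equilibrating silylation the enone gives the extended dienol ether, which takes the iminium ion at its terminus C15, the way C6 of steroidal 4-en-3-ones is functionalized. The product is used at once, since the enone could lose dimethylamine again.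

Step 5
Reactants: 10 C15-(dimethylaminomethyl) enone
Product: 11 allylic alcohol with the C7 hydroxyl syn to C17
Conditions: NaBH4, CeCl3·7H2O, MeOH, −40 → 0 °C
Reagents that add atoms: none
Why: Luche 1,2-reduction; hydride enters on the face away from the angular C17 group, so the C7 hydroxyl ends pseudo-equatorial and syn to C17. Removing the enone also ends the retro-Mannich lability of 10.

Step 6
Reactants: 11 allylic alcohol
Product: 14 trans-fused alkene with C7=C8 and H16 anti to C17, via sulfonylhydrazine adduct 12 (not isolated), via allylic diazene 13 (not isolated)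
Conditions: 2-nitrobenzenesulfonylhydrazide, PPh3, DEAD, THF, −30 °C; then 25 °C
Reagents that add atoms: 2-nitrobenzenesulfonylhydrazide NNS(=O)(=O)c1ccccc1[N+](=O)[O-] (nitrogen in 12 and 13 only)
Why: Myers reductive 1,3-transposition: Mitsunobu displacement with inversion puts nitrogen on the face anti to C17, sulfinate loss gives the diazene, and its retro-ene loss of N2 delivers hydrogen to C16 from that same face. One operation therefore sets the trans ring fusion at C16 and places the alkene at C7=C8.

Step 7
Reactants: 14 trans-fused alkene
Product: 15 amino cis-diol with the C7 hydroxyl axial and the C8 hydroxyl equatorial (both anti to C17)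
Conditions: OsO4 (2 mol %), NMO, acetone–H2O, 25 °C
Reagents that add atoms: osmium tetroxide O=[Os](=O)(=O)=O (catalytic carrier of both oxygens); N-methylmorpholine N-oxide C[N+]1([O-])CCOCC1; water O
Why: Upjohn syn-dihydroxylation; the axial C17 group on C11 is 1,3 to C8 and screens the lower face, so both oxygens enter anti to C17. C15 is still sp3 here, so no second alkene competes.

Step 8
Reactants: 15 amino cis-diol
Product: 17 C15-methylene cis-diol, via amine N-oxide 16 (not isolated)
Conditions: mCPBA, K2CO3, CH2Cl2, 0 °C; then toluene, 110 °C
Reagents that add atoms: 3-chloroperbenzoic acid OOC(=O)c1cccc(Cl)c1 (oxygen in 16 only)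
Why: Cope elimination; the N-oxide has a β-hydrogen only at C15, so the syn elimination can give nothing but the exocyclic C15 methylene.

Step 9
Reactants: 17 C15-methylene cis-diol
Product: 19 C8 monomesylate (equatorial mesylate at C8 and axial hydroxyl at C7), via stannylene acetal 18 (not isolated)
Conditions: Bu2SnO, toluene, reflux (−H2O); then MsCl, 0 → 25 °C
Reagents that add atoms: methanesulfonyl chloride CS(=O)(=O)Cl; dibutyltin oxide CCCC[Sn](=O)CCCC (tin in 18 only)
Why: Stannylene-mediated monosulfonylation of a cis-diol; in the dibutylstannylene acetal of an axial/equatorial diol the equatorial oxygen is the nucleophilic one, so the mesyl group should go to C8–O and leave the axial C7 hydroxyl free.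

Step 10
Reactants: 19 C8 monomesylate
Product: 20 trans-hydrindane C7 aldehyde
Conditions: KOtBu (1.2 equiv), t-BuOH–THF, 0 → 25 °C
Reagents that add atoms: none
Why: KOtBu deprotonates the axial C7 hydroxyl; the alkoxide drives the C7–C9 bond, which lies antiperiplanar to the equatorial C8–O bond, over to C8 as mesylate departs, and C7 becomes the formyl carbon. The closest known reaction type is the base-induced semipinacol rearrangement of cyclic cis-diol monosulfonates. Ring B (C8, C9, C10, C11, C16) forms by contraction of the six-membered ring in a single concerted 1,2-shift of carbon, without a carbocation intermediate. The new stereocentre C8 is created with inversion because C9 arrives anti to the leaving group, so the formyl group ends on the face of H16, trans to the C15 branch; this is also the arrangement an equilibration of the α-centre would favour. The step needs ring-bond migration in preference to hydride shift, elimination and oxirane closure. The locked trans-decalin chair secures this: C7–H is gauche to the mesylate, no hydrogen is antiperiplanar to an equatorial leaving group, and a cis-hydroxy sulfonate cannot close to an epoxide. Keeping C15 trigonal avoids a syn-pentane clash with the C8 substituent and removes any β-elimination path through C16.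

Step 11
Reactants: 20 trans-hydrindane C7 aldehyde
Product: 21 C12-keto C7-aldehyde
Conditions: 1 M HCl, THF, 25 °C
Reagents that add atoms: water O
Why: Acid hydrolysis of the dioxolane; the primary triisopropylsilyl ether and the 1,1-disubstituted alkene tolerate dilute acid at room temperature, and the aldehyde α-centre C8 already has its more stable configuration.

Step 12
Reactants: 21 C12-keto C7-aldehyde
Product: 22 diol with a primary C7 hydroxyl and an axial C12 hydroxyl anti to C17
Conditions: LiBH(s-Bu)3 (L-Selectride), THF, −78 → 0 °C; H2O
Reagents that add atoms: none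
Why: Hydride reduction of both carbonyls; the bulky borohydride attacks the C12 ketone from the equatorial direction (axial entry is opposed by the syn-axial hydrogens at C14 and C16) and gives the axial alcohol, as with 4,4-dimethyl-3-keto terpenoids.

Step 13
Reactants: 22 diol
Product: 23 C7,C12-dibromide with the C12 bromine equatorial and syn to C17
Conditions: CBr4, PPh3, 2,6-lutidine, toluene, 0 → 70 °C
Reagents that add atoms: tetrabromomethane BrC(Br)(Br)Br
Why: Appel bromination of both alcohols; the primary C7 oxyphosphonium is displaced readily, and the axial C12 oxyphosphonium is displaced from the rear with inversion to the equatorial bromide, the outcome known for axial neopentylic cyclohexanols. Lutidine keeps the methylene group from adding HBr.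

Step 14
Reactants: 23 dibromide
Product: 25 C15 ketone, via ozonide 24 (not isolated)
Conditions: O3, CH2Cl2, −78 °C; then Me2S, −78 → 25 °C
Reagents that add atoms: ozone [O-][O+]=O
Why: Ozonolysis with reductive work-up; alkyl bromides and the silyl ether are inert to ozone, and the neutral work-up spares the now enolizable C16.

Step 15
Reactants: 25 C15 ketone
Product: 26 C15 tertiary alcohol with axial hydroxyl syn to C17 and equatorial methyl
Conditions: MeMgBr, CeCl3, THF, −78 °C
Reagents that add atoms: methylmagnesium bromide C[Mg]Br
Why: Grignard addition in the presence of CeCl3, which suppresses enolization toward C16; the axial face of C15 is closed by the 1,3-diaxial C17 substituent, so methyl enters equatorially and the hydroxyl ends axial and syn to C17.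

Step 16
Reactants: 26 C15 tertiary alcohol
Product: 27 C7 iodide
Conditions: NaI, butan-2-one, 80 °C
Reagents that add atoms: sodium iodide [Na+].[I-]
Why: Finkelstein exchange at the primary bromide only; the secondary C12 bromide beside the quaternary C11 does not undergo SN2 under these conditions.

Step 17
Reactants: 27 C7 iodide
Product: 28 C15 trimethylsilyl ether of 27
Conditions: TMSOTf, 2,6-lutidine, CH2Cl2, −78 → 0 °C
Reagents that add atoms: trimethylsilyl triflate C[Si](C)(C)OS(=O)(=O)C(F)(F)F
Why: Silylation of the hindered tertiary alcohol with a silyl triflate; it removes the only protic group before the organometallic step and keeps this oxygen out of the later acetylation.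

Step 18
Reactants: 29 7,7-dimethyl-1,4-dioxaspiro[4.5]decan-8-one
Product: 30 (R)-7,7-dimethyl-1,4-dioxaspiro[4.5]decan-8-ol
Conditions: (S)-2-methyl-CBS-oxazaborolidine (10 mol %), BH3·SMe2, THF, −20 °C
Reagents that add atoms: none
Why: Corey–Bakshi–Shibata reduction; the quaternary α-carbon acts as the large group and the methylene as the small one, so the (S)-catalyst should give the (R)-alcohol.

Step 19
Reactants: 30 (R)-alcohol
Product: 31 (S)-8-bromo-7,7-dimethyl-1,4-dioxaspiro[4.5]decane
Conditions: CBr4, PPh3, 2,6-lutidine, toluene, 0 → 60 °C
Reagents that add atoms: tetrabromomethane BrC(Br)(Br)Br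
Why: Appel bromination with inversion (R to S) at the neopentylic carbinol; the monocyclic ring can place the oxyphosphonium group axial for rear-side entry of bromide.

Step 20
Reactants: 31 (S)-bromo ketal
Product: 32 (S)-4-bromo-3,3-dimethylcyclohexan-1-one
Conditions: 1 M HCl, THF, 25 °C
Reagents that add atoms: water O
Why: Acid hydrolysis of the ketal; the secondary bromide is stable to dilute acid, and no base is present that could remove HBr.

Step 21
Reactants: 28 C7 iodide with C15 trimethylsilyl ether; 32 (S)-4-bromo-3,3-dimethylcyclohexan-1-one
Product: 34 bis-silylated acetate (C1 acetate with C15 trimethylsilyl ether and C17 triisopropylsilyl ether), via samarium alkoxide 33 (not isolated)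
Conditions: SmI2 (2.5 equiv), NiI2 (2 mol %), THF, 0 → 25 °C; then Ac2O, DMAP, 25 °C
Reagents that add atoms: acetic anhydride CC(=O)OC(C)=O; samarium diiodide I[Sm]I (samarium in 33 only)
Why: Samarium Barbier reaction: the primary iodide is reduced selectively (secondary bromides resist SmI2 in THF without HMPA) and the C7 nucleophile adds to the ketone. Axial entry at C1 is blocked in either chair by a syn-axial methyl of C5, so C7 enters equatorially, and in the chair with equatorial bromine this puts the C1 oxygen axial and cis to bromine. Acetylating the samarium alkoxide in the flask marks this tertiary oxygen while the C15 oxygen is still silylated.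

Step 22
Reactants: 34 bis-silylated acetate
Product: 35 target CNP0182818.1
Conditions: HF·pyridine, pyridine–THF, 0 → 25 °C
Reagents that add atoms: none
Why: Fluoride-driven cleavage of both silyl ethers in one operation; the medium is not basic, so the tertiary acetate and the two secondary bromides are left alone.

## Compound list

1 | 1,5-dimethoxycyclohexa-1,4-diene | COC1=CCC=C(OC)C1 | starting material
2 | (chloromethoxy)tri(propan-2-yl)silane | ClCO[Si](C(C)C)(C(C)C)C(C)C | starting material
3 | 6-[(triisopropylsilyloxy)methyl]-1,5-dimethoxycyclohexa-1,4-diene | COC1=CCC=C(OC)C1CO[Si](C(C)C)(C(C)C)C(C)C | intermediate (not isolated)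
4 | 2-[(triisopropylsilyloxy)methyl]cyclohexane-1,3-dione | O=C1CCCC(=O)C1CO[Si](C(C)C)(C(C)C)C(C)C | intermediate
5 | but-3-en-2-one | CC(=O)C=C | starting material
6 | 2-(3-oxobutyl)-2-[(triisopropylsilyloxy)methyl]cyclohexane-1,3-dione | CC(=O)CCC1(CO[Si](C(C)C)(C(C)C)C(C)C)C(=O)CCCC1=O | intermediate (not isolated)
7 | (S)-8a-[(triisopropylsilyloxy)methyl]-3,4,8,8a-tetrahydronaphthalene-1,6(2H,7H)-dione (C12 ketone; C7 enone carbonyl; C8=C16) | CC(C)[Si](C(C)C)(C(C)C)OC[C@]12CCC(=O)C=C1CCCC2=O | intermediate
8 | C12 ethylene ketal of 7 | CC(C)[Si](C(C)C)(C(C)C)OC[C@]12CCC(=O)C=C1CCCC23OCCO3 | intermediate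
9 | tert-butyldimethylsilyl dienol ether of 8 (C7–OSi; C7=C8 and C16=C15) | CC(C)[Si](C(C)C)(C(C)C)OC[C@]12CCC(O[Si](C)(C)C(C)(C)C)=CC1=CCCC23OCCO3 | intermediate (not isolated)
10 | C15-(dimethylaminomethyl) enone (aminomethyl anti to C17) | CC(C)[Si](C(C)C)(C(C)C)OC[C@]12CCC(=O)C=C1[C@@H](CN(C)C)CCC23OCCO3 | intermediate
11 | allylic alcohol (C7–OH syn to C17; C8=C16) | CC(C)[Si](C(C)C)(C(C)C)OC[C@]12CC[C@H](O)C=C1[C@@H](CN(C)C)CCC23OCCO3 | intermediate
12 | C7 N-(2-nitrobenzenesulfonyl)hydrazine adduct (nitrogen anti to C17) | CC(C)[Si](C(C)C)(C(C)C)OC[C@]12CC[C@@H](N(N)S(=O)(=O)c4ccccc4[N+](=O)[O-])C=C1[C@@H](CN(C)C)CCC23OCCO3 | intermediate (not isolated)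
13 | C7 allylic diazene | CC(C)[Si](C(C)C)(C(C)C)OC[C@]12CC[C@@H](N=N)C=C1[C@@H](CN(C)C)CCC23OCCO3 | intermediate (not isolated)
14 | trans-fused alkene (C7=C8; H16 anti to C17; C15 aminomethyl) | CN(C)C[C@H]1CCC2(OCCO2)[C@@]3(CO[Si](C(C)C)(C(C)C)C(C)C)CCC=C[C@H]13 | intermediate
15 | amino cis-diol (C7–OH axial and C8–OH equatorial; both anti to C17) | CN(C)C[C@H]1CCC2(OCCO2)[C@@]3(CO[Si](C(C)C)(C(C)C)C(C)C)CC[C@@H](O)[C@@H](O)[C@H]13 | intermediate
16 | N-oxide of 15 | C[N+](C)([O-])C[C@H]1CCC2(OCCO2)[C@@]3(CO[Si](C(C)C)(C(C)C)C(C)C)CC[C@@H](O)[C@@H](O)[C@H]13 | intermediate (not isolated)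
17 | C15-methylene cis-diol | C=C1CCC2(OCCO2)[C@@]3(CO[Si](C(C)C)(C(C)C)C(C)C)CC[C@@H](O)[C@@H](O)[C@H]13 | intermediate
18 | dibutylstannylene acetal of 17 | C=C1CCC2(OCCO2)[C@@]3(CO[Si](C(C)C)(C(C)C)C(C)C)CC[C@H]4O[Sn](CCCC)(CCCC)O[C@H]4[C@H]13 | intermediate (not isolated)
19 | trans-decalin cis-diol monomesylate (equatorial C8–OMs; axial C7–OH; C15 methylene; C12 ketal; C17 silyl ether) | CS(=O)(=O)O[C@@H]2[C@H](O)CC[C@]3(CO[Si](C(C)C)(C(C)C)C(C)C)C4(OCCO4)CCC(=C)[C@@H]23 | intermediate
20 | trans-hydrindane C7 aldehyde (formyl on C8 syn to H16) | O=C[C@@H]2CC[C@]3(CO[Si](C(C)C)(C(C)C)C(C)C)C4(OCCO4)CCC(=C)[C@@H]23 | intermediate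
21 | C12-keto C7-aldehyde | O=C[C@@H]2CC[C@]3(CO[Si](C(C)C)(C(C)C)C(C)C)C(=O)CCC(=C)[C@@H]23 | intermediate
22 | diol (primary C7–OH; axial C12–OH anti to C17) | OC[C@@H]2CC[C@]3(CO[Si](C(C)C)(C(C)C)C(C)C)[C@H](O)CCC(=C)[C@@H]23 | intermediate
23 | C7,C12-dibromide (C12–Br equatorial and syn to C17) | BrC[C@@H]2CC[C@]3(CO[Si](C(C)C)(C(C)C)C(C)C)[C@@H](Br)CCC(=C)[C@@H]23 | intermediate
24 | C15 spiro-1,2,4-trioxolane (ozonide) of 23 | BrC[C@@H]2CC[C@]3(CO[Si](C(C)C)(C(C)C)C(C)C)[C@@H](Br)CCC4(OCOO4)[C@@H]23 | intermediate (not isolated)
25 | C15 ketone | BrC[C@@H]2CC[C@]3(CO[Si](C(C)C)(C(C)C)C(C)C)[C@@H](Br)CCC(=O)[C@@H]23 | intermediate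
26 | C15 tertiary alcohol (axial OH syn to C17; equatorial methyl) | BrC[C@@H]2CC[C@]3(CO[Si](C(C)C)(C(C)C)C(C)C)[C@@H](Br)CC[C@@](C)(O)[C@@H]23 | intermediate
27 | C7 iodide | IC[C@@H]2CC[C@]3(CO[Si](C(C)C)(C(C)C)C(C)C)[C@@H](Br)CC[C@@](C)(O)[C@@H]23 | intermediate
28 | C7 iodide with C15 trimethylsilyl ether | IC[C@@H]2CC[C@]3(CO[Si](C(C)C)(C(C)C)C(C)C)[C@@H](Br)CC[C@@](C)(O[Si](C)(C)C)[C@@H]23 | intermediate
29 | 7,7-dimethyl-1,4-dioxaspiro[4.5]decan-8-one | CC1(C)CC2(CCC1=O)OCCO2 | starting material
30 | (R)-7,7-dimethyl-1,4-dioxaspiro[4.5]decan-8-ol | CC1(C)CC2(CC[C@H]1O)OCCO2 | intermediate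
31 | (S)-8-bromo-7,7-dimethyl-1,4-dioxaspiro[4.5]decane | CC1(C)CC2(CC[C@@H]1Br)OCCO2 | intermediate
32 | (S)-4-bromo-3,3-dimethylcyclohexan-1-one | O=C1CC[C@H](Br)C(C)(C)C1 | intermediate
33 | samarium diiodide alkoxide of the C1 carbinol | I[Sm](I)O[C@]1(C[C@@H]2CC[C@]3(CO[Si](C(C)C)(C(C)C)C(C)C)[C@@H](Br)CC[C@@](C)(O[Si](C)(C)C)[C@@H]23)CC[C@H](Br)C(C)(C)C1 | intermediate (not isolated)
34 | C1 acetate with C15 trimethylsilyl ether and C17 triisopropylsilyl ether | CC(=O)O[C@]1(C[C@@H]2CC[C@]3(CO[Si](C(C)C)(C(C)C)C(C)C)[C@@H](Br)CC[C@@](C)(O[Si](C)(C)C)[C@@H]23)CC[C@H](Br)C(C)(C)C1 | intermediate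
35 | CNP0182818.1 | CC(=O)O[C@]1(C[C@@H]2CC[C@]3(CO)[C@@H](Br)CC[C@@](C)(O)[C@@H]23)CC[C@H](Br)C(C)(C)C1 | target

## Step count and least certain steps

Total: 22 steps. Longest linear sequence: 19 steps (steps 1 to 17, then 21 and 22). Steps 18 to 20 make the ring A ketone 32.

**Step 10 (key step).** The most likely failure is loss of the aldehyde to aldol condensation under the base. The other is incomplete alkoxide formation, which would let ionization of the mesylate with participation of the C16–C11 bond (an allyl-stabilized cation at C16) compete with the shift. The fallback uses the other carbinol as the leaving site, so that the better migrating ring-fusion carbon moves. It sets out from 11. Hydroboration–oxidation (BH3·THF in excess, since the dimethylamino group binds borane reversibly; then NaOH, H2O2) adds boron to C8 and hydrogen to C16 from the face anti to C17 and should give the trans-diequatorial amino diol F1. N-Oxidation to the N-oxide F2 and Cope elimination as in step 8 give the methylene trans-diol F3. MsCl in pyridine sulfonylates the unhindered equatorial C7 hydroxyl (the C8 hydroxyl is flanked by the ring fusion) to the C7 mesylate F4. KOtBu then moves C16 from C8 to C7, antiperiplanar to the equatorial C7–O bond, and gives the epimeric aldehyde F5, which the same base should equilibrate at the formyl-bearing carbon to 20, where the route is rejoined.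

**Step 21.** Poor facial selectivity at C1 is the main risk. Equatorial entry is secure, but which chair of 32 reacts is not: bromine is a weak conformational anchor, polar 4-substituents of cyclohexanones lean toward the axial position, and the chair with axial bromine leads to the C1 epimer. Reduction of a secondary bromide by SmI2 is a lesser risk. The fallback turns the same axial preference to advantage and sets the bromide afterwards. It sets out from 30 and 28. 30 is converted (NaH, 4-methoxybenzyl chloride) into the 4-methoxybenzyl ether F6 and hydrolysed (1 M HCl, THF) to the (R)-4-(4-methoxybenzyloxy) ketone F7. The Barbier coupling of 28 with F7 and acetylation as in step 21 now need the chair with the axial C4 oxygen and should give the C4-oxygenated acetate F8. DDQ frees the axial C4 alcohol F9, and Appel bromination with inversion gives 34.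

**Step 13.** At C12, elimination toward C13 (an antiperiplanar axial hydrogen is present) or a 1,2-shift from the quaternary C11 may outrun the hindered rear-side displacement. The fallback separates activation from displacement. It sets out from 22: Tf2O and pyridine at −78 °C give the bis-triflate F10, and Bu4NBr in toluene displaces the primary triflate at low temperature and the axial secondary one on warming, with inversion, to give 23.

**Step 19.** The same neopentylic displacement is at stake in ring A, with elimination toward the ring CH2 or transannular participation of a ketal oxygen as the likely failures. The fallback sets out from 30: Tf2O and 2,6-lutidine give the triflate F11, and Bu4NBr in toluene gives 31 with inversion.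

**Step 9.** Sulfonylation at the wrong oxygen, or at both, is the risk, because the equatorial C8 hydroxyl is the more hindered one. The fallback fixes the regiochemistry by a different mechanism. It sets out from 17: trimethyl orthoacetate with camphorsulfonic acid gives the cyclic orthoester F12 (not isolated), whose mild acid hydrolysis opens to the axial ester and gives the C7 acetate with free C8 hydroxyl F13. MsCl and Et3N give the acetoxy mesylate F14, and DIBAL at −78 °C removes the acetate without base to return 19.

**Step 4.** Silylation toward C9 (the cross-conjugated dienol ether) would put the aminomethyl group on the wrong carbon, and 10 may lose dimethylamine on handling. The fallback introduces the carbon first and the amine second. It sets out from 8: direct γ-methylenation (CH2(OEt)2, POCl3, NaOAc, CHCl3, reflux, as used on steroidal 4-en-3-ones) gives the C15-methylene dienone F15, and 1,6-addition of dimethylamine in THF returns 10.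

## Further compounds

F1 | step 10 | trans-diequatorial amino diol (C7–OH syn to C17; C8–OH anti to C17; H16 anti to C17) | CN(C)C[C@H]1CCC2(OCCO2)[C@@]3(CO[Si](C(C)C)(C(C)C)C(C)C)CC[C@H](O)[C@@H](O)[C@H]13
F2 | step 10 | N-oxide of F1 | C[N+](C)([O-])C[C@H]1CCC2(OCCO2)[C@@]3(CO[Si](C(C)C)(C(C)C)C(C)C)CC[C@H](O)[C@@H](O)[C@H]13
F3 | step 10 | C15-methylene trans-diol | C=C1CCC2(OCCO2)[C@@]3(CO[Si](C(C)C)(C(C)C)C(C)C)CC[C@H](O)[C@@H](O)[C@H]13
F4 | step 10 | C7 mesylate of F3 (equatorial C7–OMs; free C8–OH) | C=C1CCC2(OCCO2)[C@@]3(CO[Si](C(C)C)(C(C)C)C(C)C)CC[C@H](OS(C)(=O)=O)[C@@H](O)[C@H]13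
F5 | step 10 | epimer of 20 at the formyl-bearing carbon | O=C[C@H]2CC[C@]3(CO[Si](C(C)C)(C(C)C)C(C)C)C4(OCCO4)CCC(=C)[C@@H]23
F6 | step 21 | (R)-8-(4-methoxybenzyloxy)-7,7-dimethyl-1,4-dioxaspiro[4.5]decane | CC1(C)CC2(CC[C@H]1OCc3ccc(OC)cc3)OCCO2
F7 | step 21 | (R)-4-(4-methoxybenzyloxy)-3,3-dimethylcyclohexan-1-one | O=C1CC[C@@H](OCc2ccc(OC)cc2)C(C)(C)C1
F8 | step 21 | C1 acetate with axial C4 4-methoxybenzyl ether | CC(=O)O[C@]1(C[C@@H]2CC[C@]3(CO[Si](C(C)C)(C(C)C)C(C)C)[C@@H](Br)CC[C@@](C)(O[Si](C)(C)C)[C@@H]23)CC[C@@H](OCc4ccc(OC)cc4)C(C)(C)C1
F9 | step 21 | C1 acetate with axial C4 alcohol | CC(=O)O[C@]1(C[C@@H]2CC[C@]3(CO[Si](C(C)C)(C(C)C)C(C)C)[C@@H](Br)CC[C@@](C)(O[Si](C)(C)C)[C@@H]23)CC[C@@H](O)C(C)(C)C1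
F10 | step 13 | C7,C12-bis-triflate of 22 | FC(F)(F)S(=O)(=O)OC[C@@H]2CC[C@]3(CO[Si](C(C)C)(C(C)C)C(C)C)[C@H](OS(=O)(=O)C(F)(F)F)CCC(=C)[C@@H]23
F11 | step 19 | (R)-7,7-dimethyl-1,4-dioxaspiro[4.5]decan-8-yl triflate | CC1(C)CC2(CC[C@H]1OS(=O)(=O)C(F)(F)F)OCCO2
F12 | step 9 | cyclic methyl orthoacetate of 17 | C=C1CCC2(OCCO2)[C@@]3(CO[Si](C(C)C)(C(C)C)C(C)C)CC[C@H]4OC(C)(OC)O[C@H]4[C@H]13
F13 | step 9 | C7 axial acetate with free equatorial C8 hydroxyl | C=C1CCC2(OCCO2)[C@@]3(CO[Si](C(C)C)(C(C)C)C(C)C)CC[C@@H](OC(C)=O)[C@@H](O)[C@H]13
F14 | step 9 | C7 acetate C8 mesylate | C=C1CCC2(OCCO2)[C@@]3(CO[Si](C(C)C)(C(C)C)C(C)C)CC[C@@H](OC(C)=O)[C@@H](OS(C)(=O)=O)[C@H]13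
F15 | step 4 | C15-methylene dienone | CC(C)[Si](C(C)C)(C(C)C)OC[C@]12CCC(=O)C=C1C(=C)CCC23OCCO3
A1 | alternative 1 | open-chain diene carrying the complete bromo-hydrindane | C=C(C[C@@H]2CC[C@]3(CO)[C@@H](Br)CC[C@@](C)(O)[C@@H]23)CCC=C(C)C
A2 | alternative 1 | ring A bromohydrin (deacetyl target) | O[C@]1(C[C@@H]2CC[C@]3(CO)[C@@H](Br)CC[C@@](C)(O)[C@@H]23)CC[C@H](Br)C(C)(C)C1
A3 | alternative 2 | nonatriene (Z)-bromoacrylate | C=C/C(C)=C/[C@H](CO[Si](C)(C)C(C)(C)C)CC/C(C(=O)OC)=C/Br
A4 | alternative 2 | bromo trans-hydrindene ester | CC(C)(C)[Si](C)(C)OC[C@@H]2CC[C@]3(C(=O)OC)[C@@H](Br)CC=C(C)[C@@H]23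
A5 | alternative 3 | cyclopentane keto enone | CC(=O)[C@H]1[C@H](CO[Si](C)(C)C(C)(C)C)CC[C@]1(C(=O)OC)C(=O)C=C
A6 | alternative 3 | trans-hydrindane with C15 carbinol and C12 ketone | CC(C)(C)[Si](C)(C)OC[C@@H]2CC[C@]3(C(=O)OC)C(=O)CC[C@@](C)(O)[C@@H]23
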